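**Plan**
1. Retrosynthesis: the formate C–O bond is cut first, then C9–C10 (ring-closing metathesis, alkene saturated afterwards), then the two oxolane bonds C13–C14 and O–C1 together, then C1–C2 (Suzuki–Miyaura), C2=C3 (Takai–Utimoto) and C4–C5 (Mukaiyama aldol).
2. Forward: the C3–C9 chain with the C4 carbinol and C6 ketone is built by aldol addition and extended to a 2-isopropyl-1,3-diene; the oxolane forms in the step that joins this diene to a C10–C13 iodohydrin; the 14-membered carbocycle is closed last by metathesis.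
3. Enabling feature: in the oxolane ring (O, C12, C13, C14, C1) the carbon C1 is tertiary and allylic to C2=C3. O–C1 is therefore the bond made when an alcohol captures an allyl–palladium unit, and C13–C14 the bond made when a C13 radical adds to the CH2 end of a diene C14=C1–C2=C3.
4. Stereochemistry: C8 from rhodium/(S)-BINAP conjugate vinylation, C4 from copper bis(oxazoline) aldol catalysis, C11 and C12 from a Sharpless kinetic resolution (erythro epoxy alcohol), C1 from C12 in the annulation, E-C2=C3 from the chromium olefination.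
5. Atom numbers follow the cembrane skeleton: C1 carries isopropyl and the ring oxygen, C4 the tertiary carbinol, C6 the ketone, C8 the methyl-bearing CH, C11 the formate, C12 the methyl-bearing oxolane carbon, C13 and C14 the oxolane CH2 groups.

Key step: step 14

**Remarks on the chemistry (assumptions)**
- The target is (1S,2E,4S,8S,11R,12S) in the numbering above; names of compounds 24–27 use this numbering on the 15-oxabicyclo[10.2.1]pentadecane skeleton.
- Transient radicals and catalyst-bound species are described in the Why lines and are not numbered. Metal alkoxides that are only protonated on work-up are not numbered either.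
- Compound 10 is carried as both C6 epimers (converging at 11) and compound 24 as both C9=C10 isomers (converging at 25).
- Acetic formic anhydride is used as a preformed reagent.

**Route**

Step 1
Reactants: 1 (E)-pent-3-en-2-one; 2 potassium vinyltrifluoroborate
Product: 3 (R)-4-methylhex-5-en-2-one
Conditions: [Rh(cod)2]PF6 (3 mol %), (S)-BINAP, toluene/H2O, 105 °C
Reagents that add atoms: none
Why: Rhodium-catalysed asymmetric conjugate addition of an alkenylboron reagent to an acyclic enone (Hayashi–Miyaura reaction); the (S)-BINAP–rhodium–vinyl species is expected to add to the α-si face of the E-enone, which sets C8 (R here, S in the target once the vinyl group has become ring CH2).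

Step 2
Reactants: 3 (R)-4-methylhex-5-en-2-one
Product: 5 (R)-trimethyl[(4-methylhexa-1,5-dien-2-yl)oxy]silane, via lithium enolate 4 (not isolated)
Conditions: LiN(iPr)2, THF, −78 °C; then Me3SiCl, −78 → 0 °C
Reagents that add atoms: chlorotrimethylsilane, C[Si](C)(C)Cl
Why: Kinetic deprotonation of the methyl ketone should occur at the methyl group and not at the β-branched methylene, and O-silylation traps that enolate without touching C8.

Step 3
Reactants: 5 (R)-trimethyl[(4-methylhexa-1,5-dien-2-yl)oxy]silane; 6 methyl pyruvate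
Product: 8 methyl (2S,6R)-2-hydroxy-2,6-dimethyl-4-oxooct-7-enoate, via trimethylsilyl ether 7 (not isolated)
Conditions: [Cu((S,S)-t-Bu-box)](OTf)2 (10 mol %), THF, −78 °C; then 1 M HCl, THF, 0 °C
Reagents that add atoms: none
Why: Catalytic enantioselective Mukaiyama aldol addition of an enol silane to a pyruvate ester chelated to the divalent copper bis(oxazoline) complex; the tert-butyl groups of the (S,S)-ligand should leave the si face of the ketone open, giving the S tertiary carbinol (C4) under catalyst control, and the acid cleaves the silyl ether.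

Step 4
Reactants: 8 methyl (2S,6R)-2-hydroxy-2,6-dimethyl-4-oxooct-7-enoate
Product: 9 methyl (2S,6R)-2,6-dimethyl-4-oxo-2-[(triethylsilyl)oxy]oct-7-enoate
Conditions: Et3SiOTf, 2,6-lutidine, CH2Cl2, −78 → 0 °C
Reagents that add atoms: triethylsilyl trifluoromethanesulfonate, CC[Si](CC)(CC)OS(=O)(=O)C(F)(F)F
Why: Silyl triflate silylation of a tertiary alcohol; it blocks the retro-aldol pathway of the tertiary β-hydroxy ketone in all later basic or Lewis-acidic steps.

Step 5
Reactants: 9 methyl (2S,6R)-2,6-dimethyl-4-oxo-2-[(triethylsilyl)oxy]oct-7-enoate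
Product: 10 (2S,6R)-2,6-dimethyl-2-[(triethylsilyl)oxy]oct-7-ene-1,4-diol (both C4 epimers of this chain, C6 of the target)
Conditions: iBu2AlH (5 equiv), CH2Cl2, −78 → 0 °C; aq. potassium sodium tartrate
Reagents that add atoms: none
Why: Hydride reduction takes the ester to the primary alcohol and the ketone to the carbinol, which is reoxidised in step 6; aluminium alkoxides at low temperature should not trigger silyl migration.

Step 6
Reactants: 10 (2S,6R)-2,6-dimethyl-2-[(triethylsilyl)oxy]oct-7-ene-1,4-diol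
Product: 11 (2S,6R)-2,6-dimethyl-4-oxo-2-[(triethylsilyl)oxy]oct-7-enal
Conditions: (COCl)2, DMSO, CH2Cl2, −78 °C; Et3N, −78 → 0 °C
Reagents that add atoms: none
Why: Swern oxidation activates both hydroxyls before base is added, so the 1,4-diol should go to the keto aldehyde without lactol or lactone formation; the aldehyde has no α-hydrogen, so C4 cannot epimerise.

Step 7
Reactants: 11 (2S,6R)-2,6-dimethyl-4-oxo-2-[(triethylsilyl)oxy]oct-7-enal
Product: 12 (3R,7S,8E)-3,7-dimethyl-9-(4,4,5,5-tetramethyl-1,3,2-dioxaborolan-2-yl)-7-[(triethylsilyl)oxy]nona-1,8-dien-5-one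
Conditions: CrCl2 (8 equiv), LiI, THF, 25 °C
Reagents that add atoms: 2-(dichloromethyl)-4,4,5,5-tetramethyl-1,3,2-dioxaborolane, CC1(C)OB(C(Cl)Cl)OC1(C)C
Why: Takai–Utimoto olefination with the geminal dichromium reagent formed from the dichloromethylboronate and divalent chromium; it is selective for aldehydes over ketones and should give the E-alkenylboronate (C2=C3).

Step 8
Reactants: 13 3-methylbutan-2-one
Product: 15 3-methylbut-1-en-2-yl trifluoromethanesulfonate, via lithium enolate 14 (not isolated)
Conditions: LiN(iPr)2, THF, −78 °C; then PhNTf2, −78 → 0 °C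
Reagents that add atoms: N-phenylbis(trifluoromethanesulfonimide), O=S(=O)(N(c1ccccc1)S(=O)(=O)C(F)(F)F)C(F)(F)F
Why: Kinetic enolisation at the methyl group and O-triflation give the 1,1-disubstituted enol triflate that carries C1, C14 and the isopropyl group.

Step 9
Reactants: 12 (3R,7S,8E)-3,7-dimethyl-9-(4,4,5,5-tetramethyl-1,3,2-dioxaborolan-2-yl)-7-[(triethylsilyl)oxy]nona-1,8-dien-5-one; 15 3-methylbut-1-en-2-yl trifluoromethanesulfonate
Product: 16 (3R,7S,8E)-3,7,11-trimethyl-10-methylidene-7-[(triethylsilyl)oxy]dodeca-1,8-dien-5-one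
Conditions: Pd(PPh3)4 (5 mol %), K3PO4, THF/H2O, 25 → 40 °C
Reagents that add atoms: none
Why: Suzuki–Miyaura coupling of an alkenylboronate with an enol triflate proceeds with retention at both sp2 carbons and should give the 2-isopropyl-1,3-diene (C1–C2 bond) with the E C2=C3 bond intact.

Step 10
Reactants: 17 methacrolein; 18 vinylmagnesium bromide
Product: 19 rac-2-methylpenta-1,4-dien-3-ol
Conditions: THF, −78 → 0 °C; aq. NH4Cl
Reagents that add atoms: none
Why: 1,2-Addition of a vinyl Grignard reagent to the enal gives the racemic bis-allylic alcohol.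

Step 11
Reactants: 19 rac-2-methylpenta-1,4-dien-3-ol
Product: 20 (1R)-1-[(2S)-2-methyloxiran-2-yl]prop-2-en-1-ol
Conditions: Ti(OiPr)4 (10 mol %), D-(−)-diisopropyl tartrate (12 mol %), t-BuOOH (0.45 equiv), 4 Å molecular sieves, CH2Cl2, −20 °C
Reagents that add atoms: tert-butyl hydroperoxide, CC(C)(C)OO
Why: Sharpless asymmetric epoxidation run as a kinetic resolution: with the D-(−)-tartrate the R alcohol should be the fast-reacting enantiomer, the more electron-rich 1,1-disubstituted alkene the one epoxidised and the erythro epoxy alcohol the product, which fixes C11 (R) and C12 (S); the unreacted S alcohol is removed by chromatography.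

Step 12
Reactants: 20 (1R)-1-[(2S)-2-methyloxiran-2-yl]prop-2-en-1-ol
Product: 21 tert-butyldimethyl{[(1R)-1-[(2S)-2-methyloxiran-2-yl]prop-2-en-1-yl]oxy}silane
Conditions: t-BuMe2SiCl, imidazole, DMAP (cat.), DMF, 25 °C
Reagents that add atoms: tert-butylchlorodimethylsilane, CC(C)(C)[Si](C)(C)Cl
Why: Silylation of the secondary alcohol; the silyl ether keeps O11 from competing as a nucleophile in step 14 and, unlike an allylic ester, is inert to zerovalent palladium.

Step 13
Reactants: 21 tert-butyldimethyl{[(1R)-1-[(2S)-2-methyloxiran-2-yl]prop-2-en-1-yl]oxy}silane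
Product: 22 (2R,3R)-3-[(tert-butyldimethylsilyl)oxy]-1-iodo-2-methylpent-4-en-2-ol
Conditions: LiI, AcOH, THF, 25 °C
Reagents that add atoms: lithium iodide, [Li+].[I-]
Why: Acid-assisted SN2 opening of the 2,2-disubstituted epoxide by iodide at the unhindered CH2 (C13) leaves the oxygen and configuration at C12 untouched (the descriptor changes only because CH2I outranks C11); the adjacent siloxy group disfavours ionisation at C12.

Step 14
Reactants: 16 (3R,7S,8E)-3,7,11-trimethyl-10-methylidene-7-[(triethylsilyl)oxy]dodeca-1,8-dien-5-one; 22 (2R,3R)-3-[(tert-butyldimethylsilyl)oxy]-1-iodo-2-methylpent-4-en-2-ol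
Product: 23 (3R,7S,8E)-9-[(2S,5S)-5-{(1R)-1-[(tert-butyldimethylsilyl)oxy]prop-2-en-1-yl}-5-methyl-2-(propan-2-yl)oxolan-2-yl]-3,7-dimethyl-7-[(triethylsilyl)oxy]nona-1,8-dien-5-one
Conditions: Pd(OAc)2 (10 mol %), Xantphos (20 mol %), KOAc (2 equiv), PhCF3, 450 nm LEDs, 25 °C
Reagents that add atoms: none
Why: Proposed new method: photoexcited zerovalent palladium–Xantphos should abstract the iodine atom of 22, the β-hydroxyalkyl radical at C13 should add to the CH2 terminus C14 of the diene, and the allyl radical so formed should recombine with monovalent palladium to an η3-allylpalladium iodide over C1–C3, which the C12 hydroxyl attacks at C1 while acetate takes up HI. The closest known reaction types are the visible-light palladium-catalysed radical 1,2-carbofunctionalisation of 1,3-dienes with alkyl halides and the Larock heteroannulation of 1,3-dienes, here merged with an sp3 iodohydrin as the three-atom O–C–C partner. The oxolane is the only ring closed, by 5-exo attack of oxygen on the allyl terminus C1 anti to palladium. The new centre C1 is controlled by C12: in the envelope-like transition state the branched isopropyl group should prefer the face of the small C12 methyl and the slimmer alkenyl arm the face of the siloxyallyl branch, which gives 1S with C2 and C11 cis, while C2=C3 stays E because the bulky C4 substituent takes the syn position of the allyl unit. The step needs C14 over C3 and over the two isolated vinyl groups in the radical addition, secured by the unhindered conjugated CH2 terminus, and five-membered O–C1 over seven-membered O–C3 closure; KOAc is weak enough not to return 22 to epoxide 21 and should keep β-hydride elimination to a triene slow.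

Step 15
Reactants: 23 the oxolane diene of step 14
Product: 24 (1S,2E,4S,8R,11R,12S)-11-[(tert-butyldimethylsilyl)oxy]-4,8,12-trimethyl-1-(propan-2-yl)-4-[(triethylsilyl)oxy]-15-oxabicyclo[10.2.1]pentadeca-2,9-dien-6-one (both C9=C10 isomers)
Conditions: second-generation Grubbs catalyst RuCl2(H2IMes)(PCy3)(=CHPh) (10 mol %), toluene (1 mM), 80 °C
Reagents that add atoms: none
Why: Ring-closing metathesis of the two monosubstituted alkenes closes the 14-membered carbocycle at C9=C10, while the C2=C3 alkene between two fully substituted carbons should not engage the catalyst; the new alkene geometry is irrelevant because it is reduced next.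

Step 16
Reactants: 24 the macrocyclic diene of step 15
Product: 25 (1S,2E,4S,8S,11R,12S)-11-[(tert-butyldimethylsilyl)oxy]-4,8,12-trimethyl-1-(propan-2-yl)-4-[(triethylsilyl)oxy]-15-oxabicyclo[10.2.1]pentadec-2-en-6-one
Conditions: KO2CN=NCO2K, AcOH, CH2Cl2/MeOH, 0 → 25 °C
Reagents that add atoms: none
Why: Diimide transfers hydrogen concertedly and is very sensitive to steric hindrance, so C9=C10 should be reduced while the C2=C3 alkene flanked by two quaternary carbons, the ketone and the silyl ethers remain; no stereocentre is touched.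

Step 17
Reactants: 25 the bis-silyl ether of step 16
Product: 26 (1S,2E,4S,8S,11R,12S)-4,11-dihydroxy-4,8,12-trimethyl-1-(propan-2-yl)-15-oxabicyclo[10.2.1]pentadec-2-en-6-one
Conditions: HF·pyridine, pyridine, THF, 0 → 25 °C
Reagents that add atoms: none
Why: Buffered fluoride cleavage of both silyl ethers; the buffered medium should avoid the retro-aldol cleavage that a basic fluoride source would risk and the ionisation of the tertiary allylic C–O bonds that strong acid would risk.

Step 18
Reactants: 26 the diol of step 17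
Product: 27 (1S,2E,4S,8S,11R,12S)-4-hydroxy-4,8,12-trimethyl-6-oxo-1-(propan-2-yl)-15-oxabicyclo[10.2.1]pentadec-2-en-11-yl formate
Conditions: acetic formic anhydride (preformed), pyridine, CH2Cl2, 0 °C
Reagents that add atoms: acetic formic anhydride, CC(=O)OC=O
Why: O-Formylation with the mixed anhydride occurs at the formyl carbonyl and should take place only at the secondary C11 hydroxyl, the tertiary C4 hydroxyl being far more hindered; C11 keeps its configuration.

**Compound list**
1 | (E)-pent-3-en-2-one | C/C=C/C(C)=O | starting material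
2 | potassium vinyltrifluoroborate | [K+].C=C[B-](F)(F)F | starting material
3 | (R)-4-methylhex-5-en-2-one | CC(=O)C[C@@H](C)C=C | intermediate
4 | lithium (R)-4-methylhexa-1,5-dien-2-olate | [Li+].[O-]C(=C)C[C@@H](C)C=C | intermediate
5 | (R)-trimethyl[(4-methylhexa-1,5-dien-2-yl)oxy]silane | C=C(O[Si](C)(C)C)C[C@@H](C)C=C | intermediate
6 | methyl pyruvate | COC(=O)C(C)=O | starting material
7 | methyl (2S,6R)-2,6-dimethyl-4-oxo-2-[(trimethylsilyl)oxy]oct-7-enoate | COC(=O)[C@@](C)(O[Si](C)(C)C)CC(=O)C[C@@H](C)C=C | intermediate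
8 | methyl (2S,6R)-2-hydroxy-2,6-dimethyl-4-oxooct-7-enoate | COC(=O)[C@@](C)(O)CC(=O)C[C@@H](C)C=C | intermediate
9 | methyl (2S,6R)-2,6-dimethyl-4-oxo-2-[(triethylsilyl)oxy]oct-7-enoate | COC(=O)[C@@](C)(O[Si](CC)(CC)CC)CC(=O)C[C@@H](C)C=C | intermediate
10 | (2S,6R)-2,6-dimethyl-2-[(triethylsilyl)oxy]oct-7-ene-1,4-diol (both C4 epimers) | OC[C@@](C)(O[Si](CC)(CC)CC)CC(O)C[C@@H](C)C=C | intermediate
11 | (2S,6R)-2,6-dimethyl-4-oxo-2-[(triethylsilyl)oxy]oct-7-enal | O=C[C@@](C)(O[Si](CC)(CC)CC)CC(=O)C[C@@H](C)C=C | intermediate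
12 | (3R,7S,8E)-3,7-dimethyl-9-(4,4,5,5-tetramethyl-1,3,2-dioxaborolan-2-yl)-7-[(triethylsilyl)oxy]nona-1,8-dien-5-one | CC1(C)OB(/C=C/[C@@](C)(O[Si](CC)(CC)CC)CC(=O)C[C@@H](C)C=C)OC1(C)C | intermediate
13 | 3-methylbutan-2-one | CC(=O)C(C)C | starting material
14 | lithium 3-methylbut-1-en-2-olate | [Li+].[O-]C(=C)C(C)C | intermediate
15 | 3-methylbut-1-en-2-yl trifluoromethanesulfonate | C=C(OS(=O)(=O)C(F)(F)F)C(C)C | intermediate
16 | (3R,7S,8E)-3,7,11-trimethyl-10-methylidene-7-[(triethylsilyl)oxy]dodeca-1,8-dien-5-one | C=C(C(C)C)/C=C/[C@@](C)(O[Si](CC)(CC)CC)CC(=O)C[C@@H](C)C=C | intermediate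
17 | methacrolein | C=C(C)C=O | starting material
18 | vinylmagnesium bromide | C=C[Mg]Br | starting material
19 | rac-2-methylpenta-1,4-dien-3-ol | C=CC(O)C(C)=C | intermediate
20 | (1R)-1-[(2S)-2-methyloxiran-2-yl]prop-2-en-1-ol | C=C[C@@H](O)[C@]1(C)CO1 | intermediate
21 | tert-butyldimethyl{[(1R)-1-[(2S)-2-methyloxiran-2-yl]prop-2-en-1-yl]oxy}silane | C=C[C@@H](O[Si](C)(C)C(C)(C)C)[C@]1(C)CO1 | intermediate
22 | (2R,3R)-3-[(tert-butyldimethylsilyl)oxy]-1-iodo-2-methylpent-4-en-2-ol | C=C[C@@H](O[Si](C)(C)C(C)(C)C)[C@](C)(CI)O | intermediate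
23 | (3R,7S,8E)-9-[(2S,5S)-5-{(1R)-1-[(tert-butyldimethylsilyl)oxy]prop-2-en-1-yl}-5-methyl-2-(propan-2-yl)oxolan-2-yl]-3,7-dimethyl-7-[(triethylsilyl)oxy]nona-1,8-dien-5-one | CC(C)[C@]1(/C=C/[C@@](C)(O[Si](CC)(CC)CC)CC(=O)C[C@@H](C)C=C)CC[C@@](C)([C@H](O[Si](C)(C)C(C)(C)C)C=C)O1 | intermediate
24 | (1S,2E,4S,8R,11R,12S)-11-[(tert-butyldimethylsilyl)oxy]-4,8,12-trimethyl-1-(propan-2-yl)-4-[(triethylsilyl)oxy]-15-oxabicyclo[10.2.1]pentadeca-2,9-dien-6-one (both C9=C10 isomers) | CC(C)[C@]12/C=C/[C@@](C)(O[Si](CC)(CC)CC)CC(=O)C[C@@H](C)C=C[C@@H](O[Si](C)(C)C(C)(C)C)[C@](C)(CC1)O2 | intermediate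
25 | (1S,2E,4S,8S,11R,12S)-11-[(tert-butyldimethylsilyl)oxy]-4,8,12-trimethyl-1-(propan-2-yl)-4-[(triethylsilyl)oxy]-15-oxabicyclo[10.2.1]pentadec-2-en-6-one | CC(C)[C@]12/C=C/[C@@](C)(O[Si](CC)(CC)CC)CC(=O)C[C@@H](C)CC[C@@H](O[Si](C)(C)C(C)(C)C)[C@](C)(CC1)O2 | intermediate
26 | (1S,2E,4S,8S,11R,12S)-4,11-dihydroxy-4,8,12-trimethyl-1-(propan-2-yl)-15-oxabicyclo[10.2.1]pentadec-2-en-6-one | CC(C)[C@]12/C=C/[C@@](C)(O)CC(=O)C[C@@H](C)CC[C@@H](O)[C@](C)(CC1)O2 | intermediate
27 | (1S,2E,4S,8S,11R,12S)-4-hydroxy-4,8,12-trimethyl-6-oxo-1-(propan-2-yl)-15-oxabicyclo[10.2.1]pentadec-2-en-11-yl formate | CC(C)[C@]12/C=C/[C@@](C)(O)CC(=O)C[C@@H](C)CC[C@@H](OC=O)[C@](C)(CC1)O2 | target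

**Step count and risks**
Total steps: 18. Longest linear sequence: 13 (steps 1–7, 9, 14–18).

Step 14 (bears the label). Radical generation may be outrun by β-hydroxide elimination or simple reduction of the iodide, and the oxygen may close on the wrong face of the allyl unit (poor facial selectivity at C1). The fallback uses known chemistry only, sets out from epoxide 21 and keto aldehyde 11, and returns at 23. Epoxide 21 is opened at C13 with CH2=C=CHMgBr to give the alkynol (3R,4S)-3-[(tert-butyldimethylsilyl)oxy]-4-methyloct-1-en-7-yn-4-ol F1. Normant carbocupration of the terminal alkyne (iPrMgBr, CuBr·SMe2) followed by iodine gives the vinyl iodide (3R,4S,7Z)-3-[(tert-butyldimethylsilyl)oxy]-8-iodo-4-methyl-7-(propan-2-yl)octa-1,7-dien-4-ol F2. Nozaki–Hiyama–Kishi coupling of F2 with the aldehyde of 11 (CrCl2, NiCl2 cat., DMF; aldehyde-selective) gives the allylic alcohol F3 as both C3 epimers. Selective carbonate formation at the secondary hydroxyl (ClCO2Me, pyridine) gives the methyl carbonate F4. Tsuji–Trost cycloetherification (Pd2(dba)3 with a chiral trans-1,2-diaminocyclohexane-derived bis(2-diphenylphosphinobenzamide) ligand) then forms O–C1 through the same allyl–palladium unit, with ligand control of C1 and the E alkene from the syn allyl isomer, to give 23.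

Step 15. Initiation at the hindered siloxy-bearing vinyl group may be slow, so that oligomerisation through the other vinyl group competes with ring closure. The fallback reverses the order of the two unions; it sets out from boronate 12 and epoxide 21 and returns at 24. Cross-metathesis of 12 with an excess of 21 (second-generation Hoveyda–Grubbs catalyst RuCl2(H2IMes)(=CH-C6H4-2-OiPr)) joins C9=C10 first and gives the boronate epoxide F5. Suzuki–Miyaura coupling with triflate 15 under the conditions of step 9 gives the diene epoxide F6. LiI/AcOH as in step 13 gives the diene iodohydrin F7. The annulation of step 14, run at high dilution, would then close the oxolane and the 14-membered ring in one operation to give 24.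

Step 7. Addition of the bulky dichromium reagent to the neopentyl-type aldehyde may be sluggish, leaving room for reduction or reductive coupling of the carbonyl groups. The fallback replaces chromium olefination by alkyne hydrometalation; it sets out from 11 and returns at 16. Ohira–Bestmann homologation (dimethyl (1-diazo-2-oxopropyl)phosphonate, K2CO3, MeOH; aldehyde-selective) gives the alkyne (3S,7R)-3,7-dimethyl-3-[(triethylsilyl)oxy]non-8-en-1-yn-5-one F8. Palladium-catalysed hydrostannation (Bu3SnH, PdCl2(PPh3)2, THF), with tin going to the unhindered terminus, gives the E-vinylstannane (3R,7S,8E)-3,7-dimethyl-9-(tributylstannyl)-7-[(triethylsilyl)oxy]nona-1,8-dien-5-one F9. Stille coupling of F9 with triflate 15 (Pd(PPh3)4, LiCl, CuI, DMF) gives 16.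

**Further compounds**
F1 | step 14 | (3R,4S)-3-[(tert-butyldimethylsilyl)oxy]-4-methyloct-1-en-7-yn-4-ol | C=C[C@@H](O[Si](C)(C)C(C)(C)C)[C@@](C)(O)CCC#C
F2 | step 14 | (3R,4S,7Z)-3-[(tert-butyldimethylsilyl)oxy]-8-iodo-4-methyl-7-(propan-2-yl)octa-1,7-dien-4-ol | C=C[C@@H](O[Si](C)(C)C(C)(C)C)[C@@](C)(O)CC/C(C(C)C)=C/I
F3 | step 14 | (3R,4S,7Z,10S,14R)-3-[(tert-butyldimethylsilyl)oxy]-4,9-dihydroxy-4,10,14-trimethyl-7-(propan-2-yl)-10-[(triethylsilyl)oxy]hexadeca-1,7,15-trien-12-one (both C9 epimers) | C=C[C@@H](O[Si](C)(C)C(C)(C)C)[C@@](C)(O)CC/C(C(C)C)=C/C(O)[C@@](C)(O[Si](CC)(CC)CC)CC(=O)C[C@@H](C)C=C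
F4 | step 14 | methyl (3R,4S,7Z,10S,14R)-3-[(tert-butyldimethylsilyl)oxy]-4-hydroxy-4,10,14-trimethyl-12-oxo-7-(propan-2-yl)-10-[(triethylsilyl)oxy]hexadeca-1,7,15-trien-9-yl carbonate (both C9 epimers) | C=C[C@@H](O[Si](C)(C)C(C)(C)C)[C@@](C)(O)CC/C(C(C)C)=C/C(OC(=O)OC)[C@@](C)(O[Si](CC)(CC)CC)CC(=O)C[C@@H](C)C=C
F5 | step 15 | (1E,3S,7R,10R)-10-[(tert-butyldimethylsilyl)oxy]-3,7-dimethyl-10-[(2S)-2-methyloxiran-2-yl]-1-(4,4,5,5-tetramethyl-1,3,2-dioxaborolan-2-yl)-3-[(triethylsilyl)oxy]deca-1,8-dien-5-one (both C8=C9 isomers) | CC1(C)OB(/C=C/[C@@](C)(O[Si](CC)(CC)CC)CC(=O)C[C@@H](C)C=C[C@@H](O[Si](C)(C)C(C)(C)C)[C@]2(C)CO2)OC1(C)C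
F6 | step 15 | (3E,5S,9R,12R)-12-[(tert-butyldimethylsilyl)oxy]-5,9-dimethyl-12-[(2S)-2-methyloxiran-2-yl]-2-(propan-2-yl)-5-[(triethylsilyl)oxy]dodeca-1,3,10-trien-7-one (both C10=C11 isomers) | C=C(C(C)C)/C=C/[C@@](C)(O[Si](CC)(CC)CC)CC(=O)C[C@@H](C)C=C[C@@H](O[Si](C)(C)C(C)(C)C)[C@]1(C)CO1
F7 | step 15 | (3E,5S,9R,12R,13R)-12-[(tert-butyldimethylsilyl)oxy]-13-hydroxy-14-iodo-5,9,13-trimethyl-2-(propan-2-yl)-5-[(triethylsilyl)oxy]tetradeca-1,3,10-trien-7-one (both C10=C11 isomers) | C=C(C(C)C)/C=C/[C@@](C)(O[Si](CC)(CC)CC)CC(=O)C[C@@H](C)C=C[C@@H](O[Si](C)(C)C(C)(C)C)[C@](C)(CI)O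
F8 | step 7 | (3S,7R)-3,7-dimethyl-3-[(triethylsilyl)oxy]non-8-en-1-yn-5-one | C#C[C@@](C)(O[Si](CC)(CC)CC)CC(=O)C[C@@H](C)C=C
F9 | step 7 | (3R,7S,8E)-3,7-dimethyl-9-(tributylstannyl)-7-[(triethylsilyl)oxy]nona-1,8-dien-5-one | CCCC[Sn](CCCC)(CCCC)/C=C/[C@@](C)(O[Si](CC)(CC)CC)CC(=O)C[C@@H](C)C=C
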